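Ring A of the target (C4a, C5, C6, C7, C8, C8a) carries oxygen on C5, C7 and C8a and carbon on C4a, C6 and C8: it is a 2-acyl-4,6-dimethylphloroglucinol, the imprint of a folded, twice C-methylated poly-β-carbonyl chain. The route exploits this by disconnecting the C4a–C8a bond. A 4-hydroxy-3,5-dimethyl-2-pyranone carrying a 2-methoxycinnamoylmethyl group at C6 (7) is opened by Mg(OMe)2 and recloses by Claisen condensation, which should deliver the fully substituted ring A in one operation as the symmetric trihydroxychalcone 9. Oxidative closure of ring C, double O-methylation and C3 hydroxylation then complete the flavonol.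

Key step: step 5

Remark: lithium, magnesium and potassium salts (enolates, phenoxides) of numbered compounds are treated as forms of those compounds and carry no number of their own; 1, 2, 8, 10 and 14 are racemates or stereoisomer mixtures, which is immaterial because every stereocentre is erased before the achiral target.

Step 1
Reactants: 1 methyl 2-methyl-3-oxopentanoate (racemic)
Product: 2 methyl 2,4-dimethyl-3,5-dioxohexanoate (mixture of stereoisomers and enol forms)
Conditions: LiN(iPr)2 (2.2 equiv), THF, -78 to 0 °C; MeC(O)N(OMe)Me (1.0 equiv), -78 to 0 °C; aq. HCl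
Reagents that add atoms: N-methoxy-N-methylacetamide, CC(=O)N(C)OC
Why: LiN(iPr)2 removes the C2 and C4 protons and the more reactive C4 terminus attacks the Weinreb amide, whose chelated tetrahedral adduct blocks over-addition (γ-acylation of a β-keto ester dianion), the two stereocentres of 2 being erased in step 2.

Step 2
Reactants: 2 methyl 2,4-dimethyl-3,5-dioxohexanoate
Product: 3 4-hydroxy-3,5,6-trimethyl-2H-pyran-2-one
Conditions: DBU (1.5 equiv), toluene, reflux; aq. HCl
Reagents that add atoms: none
Why: DBU enolises the 3,5-dioxo ester and the C5 enol oxygen attacks the ester carbonyl with loss of methanol (base-mediated enol-lactonisation to a 4-hydroxy-2-pyranone), the stabilised pyranone driving the closure and removing both stereocentres.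

Step 3
Reactants: 4 (E)-2-methoxycinnamic acid
Product: 6 (E)-N-methoxy-3-(2-methoxyphenyl)-N-methylprop-2-enamide, via acyl imidazole 5 (not isolated)
Conditions: CDI (1.1 equiv), CH2Cl2, rt; MeNH(OMe)·HCl (1.2 equiv), rt
Reagents that add atoms: N,O-dimethylhydroxylamine hydrochloride, CNOC.Cl (N(OMe)Me group of 6); 1,1'-carbonyldiimidazole, O=C(n1ccnc1)n1ccnc1 (imidazolyl group of 5 only, lost again on the way to 6)
Why: Activation of the acid as its acyl imidazole and aminolysis by N,O-dimethylhydroxylamine (CDI amide coupling, Weinreb amide formation) is mild enough to leave the E-alkene and the aryl ether untouched.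

Step 4
Reactants: 3 4-hydroxy-3,5,6-trimethyl-2H-pyran-2-one; 6 (E)-N-methoxy-3-(2-methoxyphenyl)-N-methylprop-2-enamide
Product: 7 4-hydroxy-6-[(E)-4-(2-methoxyphenyl)-2-oxobut-3-enyl]-3,5-dimethyl-2H-pyran-2-one
Conditions: 3, LiN(iPr)2 (2.1 equiv), THF, -78 to -20 °C; 6, -78 to -20 °C; aq. HCl
Reagents that add atoms: none
Why: The first equivalent of base removes the 4-OH proton and the second a proton of the 6-methyl group, the only methyl conjugated as a vinylogue to the ring carbonyls, and this carbon adds 1,2 to the Weinreb amide (acylation of a 4-hydroxy-6-methyl-2-pyranone dianion), the lithium-chelated adduct persisting until the acidic quench so that the acidic product methylene cannot consume the dianion.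

Step 5
Reactants: 7 4-hydroxy-6-[(E)-4-(2-methoxyphenyl)-2-oxobut-3-enyl]-3,5-dimethyl-2H-pyran-2-one
Product: 9 (E)-3-(2-methoxyphenyl)-1-(2,4,6-trihydroxy-3,5-dimethylphenyl)prop-2-en-1-one, via triketo ester 8 (not isolated)
Conditions: Mg(OMe)2 (8 equiv), MeOH, reflux; cold 1 M HCl
Reagents that add atoms: Mg(OMe)2, CO[Mg]OC (methoxy group of 8 only; it is expelled again on ring closure and 9 keeps no reagent atom)
Why: Methoxide adds to the lactone carbonyl of 7 and opens the ring to the magnesium-chelated triketo ester 8, whose methylene between two ketones attacks the ester carbonyl, expels methoxide and leaves a triketone that tautomerises to the arene, so that the C4a–C8a bond (flavone numbering) and ring A arise together. The closest known reaction type is the Mg(OMe)2-mediated Claisen recyclisation of 6-(2-oxoalkyl)-4-hydroxy-2-pyranones and 3,5,7-triketo esters to acylphloroglucinols. Ring A closes in a 6-exo-trig mode, the ester C=O lying outside the new six-membered ring. No stereocentre is created, and the two epimerisable methine centres of 8 vanish on aromatisation. The step needs Claisen closure to win over aldol closure, re-lactonisation and attack on the enone: the only carbon that could start a six-membered aldol closure is a methyl-bearing methine whose adduct holds a quaternary carbon, cannot dehydrate to an arene and therefore reverts, while magnesium chelation fixes the 1,3-diketone enolate next to the ester and irreversible aromatisation drains the equilibria. The enone is shielded because it belongs to the extended enolate in 7 and 8 and to the chelated phenoxide of the product, which should also keep the chalcone open until the cold acidic quench, and the symmetry of the new ring makes either ortho hydroxyl usable for closing ring C.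

Step 6
Reactants: 9 (E)-3-(2-methoxyphenyl)-1-(2,4,6-trihydroxy-3,5-dimethylphenyl)prop-2-en-1-one
Product: 11 5,7-dihydroxy-2-(2-methoxyphenyl)-6,8-dimethyl-4H-chromen-4-one, via flavanone 10 (not isolated)
Conditions: I2 (10 mol %), DMSO, 120 °C
Reagents that add atoms: none
Why: Oxa-Michael closure by either of the two equivalent ortho hydroxyls gives flavanone 10, which is iodinated at C3 and loses HI while DMSO reoxidises the iodide (iodine/DMSO oxidative cyclisation of a 2'-hydroxychalcone to a flavone), and ring A has no free CH, so nuclear iodination cannot compete.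

Step 7
Reactants: 11 5,7-dihydroxy-2-(2-methoxyphenyl)-6,8-dimethyl-4H-chromen-4-one
Product: 13 5,7-dimethoxy-2-(2-methoxyphenyl)-6,8-dimethyl-4H-chromen-4-one, via 7-O-methyl ether 12 (not isolated)
Conditions: Me2SO4 (4 equiv), K2CO3 (5 equiv), acetone, reflux
Reagents that add atoms: dimethyl sulfate, COS(=O)(=O)OC
Why: The acidic 7-OH should be methylated first and the chelated, methyl-flanked 5-OH should follow under prolonged reflux with excess of the hard electrophile (Williamson-type phenol O-methylation), C-methylation being unlikely because every carbon of ring A is substituted.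

Step 8
Reactants: 13 5,7-dimethoxy-2-(2-methoxyphenyl)-6,8-dimethyl-4H-chromen-4-one
Product: 15 3-hydroxy-5,7-dimethoxy-2-(2-methoxyphenyl)-6,8-dimethyl-4H-chromen-4-one, via flavone epoxide 14 (not isolated)
Conditions: DMDO (acetone solution, 1.5-2 equiv), CH2Cl2, 0 °C to rt; evaporate; p-TsOH·H2O (cat.), CH2Cl2, rt
Reagents that add atoms: dimethyldioxirane, CC1(C)OO1
Why: Dimethyldioxirane epoxidises the enol-ether-like C2=C3 bond and acid then opens the epoxide at the oxygen- and aryl-stabilised C2, loss of the C3 proton giving the 3-hydroxyflavone (epoxidation of a flavone and acid isomerisation of its 2,3-epoxide), so the transient stereocentres of 14 disappear.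

Compound list
1 | methyl 2-methyl-3-oxopentanoate (racemic) | CCC(=O)C(C)C(=O)OC | starting material
2 | methyl 2,4-dimethyl-3,5-dioxohexanoate (mixture of stereoisomers and enol forms) | CC(=O)C(C)C(=O)C(C)C(=O)OC | intermediate
3 | 4-hydroxy-3,5,6-trimethyl-2H-pyran-2-one | Cc1oc(=O)c(C)c(O)c1C | intermediate
4 | (E)-2-methoxycinnamic acid, (E)-3-(2-methoxyphenyl)prop-2-enoic acid | COc1ccccc1/C=C/C(=O)O | starting material
5 | (E)-1-(imidazol-1-yl)-3-(2-methoxyphenyl)prop-2-en-1-one (acyl imidazole, not isolated) | COc1ccccc1/C=C/C(=O)n1ccnc1 | intermediate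
6 | (E)-N-methoxy-3-(2-methoxyphenyl)-N-methylprop-2-enamide | COc1ccccc1/C=C/C(=O)N(C)OC | intermediate
7 | 4-hydroxy-6-[(E)-4-(2-methoxyphenyl)-2-oxobut-3-enyl]-3,5-dimethyl-2H-pyran-2-one | COc1ccccc1/C=C/C(=O)Cc1oc(=O)c(C)c(O)c1C | intermediate
8 | methyl (E)-9-(2-methoxyphenyl)-2,4-dimethyl-3,5,7-trioxonon-8-enoate (triketo ester, formed as its magnesium enolate, stereoisomer mixture, not isolated) | COC(=O)C(C)C(=O)C(C)C(=O)CC(=O)/C=C/c1ccccc1OC | intermediate
9 | (E)-3-(2-methoxyphenyl)-1-(2,4,6-trihydroxy-3,5-dimethylphenyl)prop-2-en-1-one | COc1ccccc1/C=C/C(=O)c1c(O)c(C)c(O)c(C)c1O | intermediate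
10 | 5,7-dihydroxy-2-(2-methoxyphenyl)-6,8-dimethylchroman-4-one (flavanone, racemic, not isolated) | COc1ccccc1C1CC(=O)c2c(O)c(C)c(O)c(C)c2O1 | intermediate
11 | 5,7-dihydroxy-2-(2-methoxyphenyl)-6,8-dimethyl-4H-chromen-4-one | COc1ccccc1-c1cc(=O)c2c(O)c(C)c(O)c(C)c2o1 | intermediate
12 | 5-hydroxy-7-methoxy-2-(2-methoxyphenyl)-6,8-dimethyl-4H-chromen-4-one (7-O-methyl ether, not isolated) | COc1ccccc1-c1cc(=O)c2c(O)c(C)c(OC)c(C)c2o1 | intermediate
13 | 5,7-dimethoxy-2-(2-methoxyphenyl)-6,8-dimethyl-4H-chromen-4-one | COc1ccccc1-c1cc(=O)c2c(OC)c(C)c(OC)c(C)c2o1 | intermediate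
14 | 4,6-dimethoxy-1a-(2-methoxyphenyl)-3,5-dimethyl-1a,7a-dihydro-7H-oxireno[2,3-b]chromen-7-one (flavone 2,3-epoxide, racemic, ring fusion necessarily cis, not isolated) | COc1ccccc1C12OC1C(=O)c1c(OC)c(C)c(OC)c(C)c1O2 | intermediate
15 | 3-hydroxy-5,7-dimethoxy-2-(2-methoxyphenyl)-6,8-dimethyl-4H-chromen-4-one | COc1ccccc1-c1oc2c(C)c(OC)c(C)c(OC)c2c(=O)c1O | target

Total step count: 8. Longest linear sequence: 7 steps (steps 1, 2, 4, 5, 6, 7, 8); step 3 is a one-step side branch.

Steps most likely to fail

Step 5. Conjugate addition of methoxide or of an internal carbon nucleophile to the enone, or retro-Claisen loss of the cinnamoyl unit, may outrun attack on the ester; partial closure of the product to flavanone 10 on work-up would be harmless, since step 6 accepts both. The fallback folds the ring without the enone and attaches the styryl unit afterwards. It sets out from 3, whose dianion (LiN(iPr)2, THF) is acylated with N-methoxy-N-methylacetamide to give 4-hydroxy-3,5-dimethyl-6-(2-oxopropyl)-2H-pyran-2-one F1. Mg(OMe)2 in refluxing MeOH should fold this to 1-(2,4,6-trihydroxy-3,5-dimethylphenyl)ethan-1-one F2. Two equivalents of Me2SO4 with K2CO3 in acetone should leave only the chelated hydroxyl free, giving 1-(2-hydroxy-4,6-dimethoxy-3,5-dimethylphenyl)ethan-1-one F3. Claisen–Schmidt condensation with commercial 2-methoxybenzaldehyde (KOH, EtOH) should then give (E)-1-(2-hydroxy-4,6-dimethoxy-3,5-dimethylphenyl)-3-(2-methoxyphenyl)prop-2-en-1-one F4. I2 in DMSO closes F4 to 13, where the route resumes at step 8.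

Step 4. The soft dianion may add 1,4 to the cinnamoyl unit, or the base may attack the N-methoxy group of the Weinreb amide instead of forming the C–C bond. The fallback replaces acylation by aldehyde addition and oxidation. It sets out from 3, whose dianion should add 1,2 to commercial (E)-2-methoxycinnamaldehyde to give racemic 4-hydroxy-6-[(E)-2-hydroxy-4-(2-methoxyphenyl)but-3-enyl]-3,5-dimethyl-2H-pyran-2-one F5. Oxidation of this allylic alcohol with MnO2 in CH2Cl2 returns to the route at 7.

Step 8. Oxidation of the very electron-rich ring A may compete, or epoxidation of the twisted, hindered C2=C3 bond may stay incomplete. The fallback hydroxylates C3 through an organoboron intermediate. It sets out from 13, which is deprotonated at C3 with LiN(iPr)2 in THF at -78 °C and trapped with B(OMe)3 to give dimethyl [5,7-dimethoxy-2-(2-methoxyphenyl)-6,8-dimethyl-4-oxo-4H-chromen-3-yl]boronate F6. Oxidation in the same flask with H2O2 and AcOH returns to the route at the target 15.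

Further compounds
F1 | step 5 | 4-hydroxy-3,5-dimethyl-6-(2-oxopropyl)-2H-pyran-2-one | CC(=O)Cc1oc(=O)c(C)c(O)c1C
F2 | step 5 | 1-(2,4,6-trihydroxy-3,5-dimethylphenyl)ethan-1-one | CC(=O)c1c(O)c(C)c(O)c(C)c1O
F3 | step 5 | 1-(2-hydroxy-4,6-dimethoxy-3,5-dimethylphenyl)ethan-1-one | CC(=O)c1c(O)c(C)c(OC)c(C)c1OC
F4 | step 5 | (E)-1-(2-hydroxy-4,6-dimethoxy-3,5-dimethylphenyl)-3-(2-methoxyphenyl)prop-2-en-1-one | COc1ccccc1/C=C/C(=O)c1c(O)c(C)c(OC)c(C)c1OC
F5 | step 4 | 4-hydroxy-6-[(E)-2-hydroxy-4-(2-methoxyphenyl)but-3-enyl]-3,5-dimethyl-2H-pyran-2-one (racemic) | COc1ccccc1/C=C/C(O)Cc1oc(=O)c(C)c(O)c1C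
F6 | step 8 | dimethyl [5,7-dimethoxy-2-(2-methoxyphenyl)-6,8-dimethyl-4-oxo-4H-chromen-3-yl]boronate | COB(OC)c1c(-c2ccccc2OC)oc2c(C)c(OC)c(C)c(OC)c2c1=O
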